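**Retrosynthetic overview**
- C8–C9 (last C–C bond): Stille coupling of iodoalkene 29 (rings A and B complete) with the peroxyketal-masked alkenylstannane 33 (fragment C); ketal hydrolysis then frees the hydroperoxide.
- Ring B (formed second): C2'–C3' bond by rhodium-catalysed aldehyde C–H activation (alkyne hydroacylation) of lactol 27, itself made from the C6-hydroxy acid by lactonisation and partial reduction.
- C5–C1': Ireland–Claisen rearrangement of ester 18 (ring A alkynol 10 + fragment B acid 17), the ring A carbinol passing its chirality to C5; C1–OH by Mukaiyama hydration, iodoalkene by zirconium-catalysed carboalumination.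
- Ring A (formed first): nickel-catalysed syn-aldol of 6 with enal 3, ring-closing metathesis, aldehyde-to-alkyne homologation (fragment A, 10).
- Fragment B from (S)-but-3-yn-2-ol and methyl acetoacetate (SN2 with inversion); fragment C from 2-methylbut-3-yn-2-ol (perhydrolysis, ketalisation, hydrostannation).

Atom labels: ring A = C1 (carbinol), C2, C3 (bears C7), C4, C5; C6 = CH2O on C1; side chain C7(CH3)=C8–C9=C10–C11(CH3)2OOH; ring B = C1' (on C5), C2' (C=O), C3'=C4', C5' (CH3).
The enantiomer of the nickel bis(oxazoline) catalyst that gives the (2S,3S) aldol 7 is used in step 4.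

**Route**

Step 1
Reactants: 1 2-methylidenepropane-1,3-diol
Product: 2 mono-TBS ether
Conditions: NaH (1.0 equiv), THF, 0 °C; TBSCl (1.0 equiv), 0 °C → rt
Reagents that add atoms: tert-butyl(chloro)dimethylsilane, CC(C)(C)[Si](C)(C)Cl
Why: O-silylation of the sparingly soluble monosodium alkoxide of the symmetric diol gives the mono-ether selectively (monosilylation of a diol).

Step 2
Reactants: 2 mono-TBS ether
Product: 3 silyloxymethyl acrolein
Conditions: Dess–Martin periodinane, CH2Cl2, 0 °C → rt
Reagents that add atoms: none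
Why: Dess–Martin oxidation of the allylic alcohol gives the α-branched enal without touching the silyl ether.

Step 3
Reactants: 4 pent-4-enoyl chloride; 5 1,3-thiazolidine-2-thione
Product: 6 N-pentenoyl thiazolidinethione
Conditions: Et3N, CH2Cl2, 0 °C
Reagents that add atoms: none
Why: N-acylation by the acid chloride gives the activated imide needed for soft enolisation and later for direct reduction to the aldehyde.

Step 4
Reactants: 3 silyloxymethyl acrolein; 6 N-pentenoyl thiazolidinethione
Product: 7 syn-aldol silyl ether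
Conditions: [Ni(tBu-box)](OTf)2 (10 mol%, antipode that gives (2S,3S)-7), 2,6-lutidine, TMSOTf, toluene/CH2Cl2, −78 → −20 °C
Reagents that add atoms: trimethylsilyl trifluoromethanesulfonate, C[Si](C)(C)OS(=O)(=O)C(F)(F)F
Why: Catalytic enantioselective syn-aldol addition (divalent nickel bis(oxazoline) complex, soft enolisation, silyl triflate turnover): the chelated Z-enolate of 6 adds through a closed transition state to one face of enal 3 and sets C2 and C3 as (2S,3S), the syn relation that later places the carbinol oxygen and C7 cis on ring A.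

Step 5
Reactants: 7 syn-aldol silyl ether
Product: 8 cyclopentenyl acylthiazolidinethione
Conditions: second-generation Grubbs catalyst (H2IMes)(PCy3)Cl2Ru=CHPh (3 mol%), CH2Cl2, 40 °C
Reagents that add atoms: none
Why: Ring-closing metathesis of the 1,6-diene forms ring A as the trisubstituted cyclopentene (C1=C5) and leaves both stereocentres untouched.

Step 6
Reactants: 8 cyclopentenyl acylthiazolidinethione
Product: 10 ring A alkynol, via cyclopentene carbaldehyde 9 (not isolated)
Conditions: i-Bu2AlH, CH2Cl2, −78 °C; then MeOH, K2CO3, dimethyl (1-diazo-2-oxopropyl)phosphonate, −78 °C → rt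
Reagents that add atoms: dimethyl (1-diazo-2-oxopropyl)phosphonate, CC(=O)C(=[N+]=[N-])P(=O)(OC)OC
Why: Hydride reduction of the activated imide stops at the aldehyde, and Ohira–Bestmann (Seyferth–Gilbert) homologation in the same flask converts it into the terminal alkyne C7≡C8 while methanolysis removes the trimethylsilyl ether, so the epimerisable cis aldehyde is never isolated.

Step 7
Reactants: 11 (S)-but-3-yn-2-ol
Product: 12 TIPS-alkynol
Conditions: n-BuLi (2.1 equiv), THF, −78 → 0 °C; i-Pr3SiCl (1.0 equiv), 0 °C → rt; H2O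
Reagents that add atoms: chlorotri(propan-2-yl)silane, CC(C)[Si](Cl)(C(C)C)C(C)C
Why: The alkoxide–acetylide dianion is silylated on carbon by the bulky chlorosilane (C-silylation of an acetylide), which caps this alkyne for every step up to the lactone.

Step 8
Reactants: 12 TIPS-alkynol
Product: 13 propargylic mesylate
Conditions: MsCl, Et3N, CH2Cl2, −20 °C
Reagents that add atoms: methanesulfonyl chloride, CS(=O)(=O)Cl
Why: O-sulfonylation turns the secondary propargylic alcohol into a leaving group with retention of configuration.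

Step 9
Reactants: 13 propargylic mesylate; 14 methyl acetoacetate
Product: 15 alkylated acetoacetate
Conditions: NaH, THF/DMF, 0 °C; then 13, 50 °C
Reagents that add atoms: none
Why: SN2 alkylation of the sodium acetoacetate enolate inverts the propargylic carbon and so sets the future C5' stereocentre, the bulky silyl cap disfavouring SN2′ attack at the alkyne terminus.

Step 10
Reactants: 15 alkylated acetoacetate
Product: 16 alkynoate methyl ester
Conditions: NaOMe (0.5 equiv), MeOH, 50 °C
Reagents that add atoms: none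
Why: Retro-Claisen deacetylation by methoxide removes the acetyl group as methyl acetate and cannot touch the β-stereocentre.

Step 11
Reactants: 16 alkynoate methyl ester
Product: 17 fragment B acid
Conditions: LiOH, THF/H2O, rt; then 1 M HCl
Reagents that add atoms: lithium hydroxide, [Li+].[OH-]
Why: Saponification gives the acid, whose stereocentre is β to the carboxyl group and cannot epimerise.

Step 12
Reactants: 10 ring A alkynol; 17 fragment B acid
Product: 18 allylic ester
Conditions: DCC, DMAP (cat.), CH2Cl2, 0 °C → rt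
Reagents that add atoms: none
Why: Steglich esterification joins fragments A and B at the ring A carbinol without affecting any stereocentre.

Step 13
Reactants: 18 allylic ester
Product: 21 Claisen acid, via silyl ketene acetal 19 (not isolated), via trimethylsilyl ester 20 (not isolated)
Conditions: LiN(i-Pr)2 (2.4 equiv), THF/DMPU, −78 °C; TMSCl; −78 → 50 °C; then K2CO3, MeOH, rt; 1 M HCl
Reagents that add atoms: none
Why: Ireland–Claisen rearrangement: the Z(O)-enolate formed in THF/DMPU (C5' cis to O–Li) is trapped as the silyl ketene acetal and rearranges through a boat transition state, the chair being blocked by the ring substituent cis to the ester oxygen, so the C5–C1' bond forms on the face that carried that oxygen (C5 cis to C3) and C1' is set (S) with C5' outside the ring; the second equivalent of base C-silylates the ring A alkyne, which K2CO3/MeOH frees again.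

Step 14
Reactants: 21 Claisen acid
Product: 22 hydroxy acid
Conditions: Co(acac)2 (20 mol%), PhSiH3, O2 (1 atm), THF, rt
Reagents that add atoms: dioxygen, O=O
Why: Mukaiyama hydration: hydrogen-atom transfer from the cobalt hydride to C2 of the only alkene gives the tertiary C1 radical, which captures O2 on the face opposite the adjacent C5 substituent and the C3 ethynyl group, so the hydroxyl ends up trans to both (C1 R); the alkynes do not react under these conditions.

Step 15
Reactants: 22 hydroxy acid
Product: 24 iodoalkene hydroxy acid, via alkenylalane 23 (not isolated)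
Conditions: AlMe3, Cp2ZrCl2 (0.5 equiv), CH2Cl2, 0 °C → rt; then I2, THF, −30 → 0 °C; aq. KNaC4H4O6 (potassium sodium tartrate)/Na2S2O3
Reagents that add atoms: trimethylaluminium, C[Al](C)C; iodine, II
Why: Zirconium-catalysed carboalumination (Negishi methylalumination) adds CH3 and Al syn across the only terminal alkyne with Al at the terminal carbon, and iodinolysis with retention gives the (E)-iodoalkene; the silyl-capped alkyne is inert and the acid and alcohol are carried as aluminium salts.

Step 16
Reactants: 24 iodoalkene hydroxy acid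
Product: 26 bicyclic lactone, via dihydroxy acid 25 (not isolated)
Conditions: Bu4NF, THF, rt; aq. NH4Cl; then PPTS (cat.), CH2Cl2, rt
Reagents that add atoms: none
Why: Fluoride cleaves both silyl groups and the freed C6 hydroxyl lactonises onto the cis-disposed carboxyl group (six-membered ring; the trans-disposed tertiary hydroxyl cannot), which marks C6–OH apart from C1–OH and readies C2' for reduction.

Step 17
Reactants: 26 bicyclic lactone
Product: 27 lactol
Conditions: i-Bu2AlH (2.2 equiv), CH2Cl2, −78 °C
Reagents that add atoms: none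
Why: Partial reduction of the δ-lactone at −78 °C stops at the lactol (lactone-to-lactol reduction), a masked δ-hydroxy aldehyde.

Step 18
Reactants: 27 lactol
Product: 28 enone diol
Conditions: [Rh(dppe)]2(BF4)2 (5 mol%), acetone, 25 → 45 °C
Reagents that add atoms: none
Why: Proposed new method: the lactol is in ring–chain equilibrium with the δ-hydroxy aldehyde, whose formyl C–H adds oxidatively to the cationic monovalent rhodium centre held by the pendant terminal alkyne; hydrorhodation of the alkyne (H to C4', Rh to C3'), isomerisation of the alkenyl rhodium and C–C reductive elimination close ring B as the cyclopent-2-enone by net trans addition, leaving the C1' and C5' centres untouched under neutral conditions; the closest known reaction is the rhodium-catalysed trans-hydroacylation of internal 4-alkynals to cyclopentenones, here extended to a terminal alkyne and to an aldehyde released from a lactol.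

Step 19
Reactants: 28 enone diol
Product: 29 iodoalkene acetate
Conditions: Ac2O (1.2 equiv), pyridine, CH2Cl2, 0 °C
Reagents that add atoms: acetic anhydride, CC(=O)OC(C)=O
Why: Selective acylation of the primary hydroxyl (the tertiary one is inert without an acyl-transfer catalyst) traps the open hydroxy ketone form as the C6 acetate under conditions too mild to epimerise C1'.

Step 20
Reactants: 30 2-methylbut-3-yn-2-ol
Product: 31 propargylic hydroperoxide
Conditions: 50% aq. H2O2, H2SO4 (cat.), 0 °C → rt
Reagents that add atoms: hydrogen peroxide, OO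
Why: Acid-catalysed perhydrolysis (SN1 through the tertiary propargylic cation) exchanges OH for OOH.

Step 21
Reactants: 31 propargylic hydroperoxide
Product: 32 peroxyketal alkyne
Conditions: 2-methoxypropene, PPTS (cat.), CH2Cl2, 0 °C
Reagents that add atoms: 2-methoxypropene, COC(C)=C
Why: Acid-catalysed addition of the hydroperoxide to the enol ether gives the mixed peroxyketal, which masks the O–O–H group as a hindered dialkyl peroxide.

Step 22
Reactants: 32 peroxyketal alkyne
Product: 33 fragment C stannane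
Conditions: Bu3SnH, PdCl2(PPh3)2 (2 mol%), THF, 0 °C
Reagents that add atoms: tributyltin hydride, CCCC[SnH](CCCC)CCCC
Why: Palladium-catalysed syn-hydrostannation places tin at the terminal carbon, away from the quaternary centre, and gives the (E)-alkenylstannane that fixes the C9=C10 geometry.

Step 23
Reactants: 29 iodoalkene acetate; 33 fragment C stannane
Product: 34 protected dienyl peroxide
Conditions: PdCl2(MeCN)2 (5 mol%), DMF, rt, dark
Reagents that add atoms: none
Why: Stille cross-coupling under ligand-free, base-free zerovalent palladium catalysis forms the C8–C9 bond with retention of both alkene geometries, and the neutral room-temperature conditions spare the dialkyl peroxide and the epimerisable C1' centre.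

Step 24
Reactants: 34 protected dienyl peroxide
Product: 35 target
Conditions: AcOH/THF/H2O (4:2:1), rt
Reagents that add atoms: none
Why: Mild acid hydrolysis of the mixed peroxyketal (acetal cleavage) releases the tertiary hydroperoxide without ionising the allylic C–O bond or touching the acetate, the enone or C1'.

**Compound list**

1 | 2-methylidenepropane-1,3-diol | C=C(CO)CO | starting material
2 | mono-TBS ether: 2-({[tert-butyl(dimethyl)silyl]oxy}methyl)prop-2-en-1-ol | C=C(CO)CO[Si](C)(C)C(C)(C)C | intermediate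
3 | silyloxymethyl acrolein: 2-({[tert-butyl(dimethyl)silyl]oxy}methyl)prop-2-enal | C=C(C=O)CO[Si](C)(C)C(C)(C)C | intermediate
4 | pent-4-enoyl chloride | C=CCCC(Cl)=O | starting material
5 | 1,3-thiazolidine-2-thione | S=C1NCCS1 | starting material
6 | N-pentenoyl thiazolidinethione: 1-(2-sulfanylidene-1,3-thiazolidin-3-yl)pent-4-en-1-one | C=CCCC(=O)N1CCSC1=S | intermediate
7 | syn-aldol silyl ether: (2S,3S)-4-({[tert-butyl(dimethyl)silyl]oxy}methyl)-2-(prop-2-en-1-yl)-1-(2-sulfanylidene-1,3-thiazolidin-3-yl)-3-[(trimethylsilyl)oxy]pent-4-en-1-one | C=CC[C@H](C(=O)N1CCSC1=S)[C@H](O[Si](C)(C)C)C(=C)CO[Si](C)(C)C(C)(C)C | intermediate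
8 | cyclopentenyl acylthiazolidinethione: [(1S,2S)-3-({[tert-butyl(dimethyl)silyl]oxy}methyl)-2-[(trimethylsilyl)oxy]cyclopent-3-en-1-yl](2-sulfanylidene-1,3-thiazolidin-3-yl)methanone | CC(C)(C)[Si](C)(C)OCC1=CC[C@H](C(=O)N2CCSC2=S)[C@@H]1O[Si](C)(C)C | intermediate
9 | cyclopentene carbaldehyde (not isolated): (1S,2S)-3-({[tert-butyl(dimethyl)silyl]oxy}methyl)-2-[(trimethylsilyl)oxy]cyclopent-3-ene-1-carbaldehyde | CC(C)(C)[Si](C)(C)OCC1=CC[C@H](C=O)[C@@H]1O[Si](C)(C)C | intermediate
10 | ring A alkynol: (1S,5R)-2-({[tert-butyl(dimethyl)silyl]oxy}methyl)-5-ethynylcyclopent-2-en-1-ol | CC(C)(C)[Si](C)(C)OCC1=CC[C@H](C#C)[C@@H]1O | intermediate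
11 | (2S)-but-3-yn-2-ol | C#C[C@H](C)O | starting material
12 | TIPS-alkynol: (2S)-4-[tri(propan-2-yl)silyl]but-3-yn-2-ol | CC(C)[Si](C(C)C)(C(C)C)C#C[C@H](C)O | intermediate
13 | propargylic mesylate: (2S)-4-[tri(propan-2-yl)silyl]but-3-yn-2-yl methanesulfonate | CC(C)[Si](C(C)C)(C(C)C)C#C[C@H](C)OS(C)(=O)=O | intermediate
14 | methyl acetoacetate (methyl 3-oxobutanoate) | COC(=O)CC(C)=O | starting material
15 | alkylated acetoacetate: methyl (3S)-2-acetyl-3-methyl-5-[tri(propan-2-yl)silyl]pent-4-ynoate (both C-2 epimers) | CC(C)[Si](C(C)C)(C(C)C)C#C[C@@H](C)C(C(C)=O)C(=O)OC | intermediate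
16 | alkynoate methyl ester: methyl (3S)-3-methyl-5-[tri(propan-2-yl)silyl]pent-4-ynoate | CC(C)[Si](C(C)C)(C(C)C)C#C[C@@H](C)CC(=O)OC | intermediate
17 | fragment B acid: (3S)-3-methyl-5-[tri(propan-2-yl)silyl]pent-4-ynoic acid | CC(C)[Si](C(C)C)(C(C)C)C#C[C@@H](C)CC(=O)O | intermediate
18 | allylic ester: (1S,5R)-2-({[tert-butyl(dimethyl)silyl]oxy}methyl)-5-ethynylcyclopent-2-en-1-yl (3S)-3-methyl-5-[tri(propan-2-yl)silyl]pent-4-ynoate | CC(C)(C)[Si](C)(C)OCC1=CC[C@H](C#C)[C@@H]1OC(=O)C[C@H](C)C#C[Si](C(C)C)(C(C)C)C(C)C | intermediate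
19 | silyl ketene acetal (not isolated): {[(1Z,3S)-1-{[(1S,5R)-2-({[tert-butyl(dimethyl)silyl]oxy}methyl)-5-[(trimethylsilyl)ethynyl]cyclopent-2-en-1-yl]oxy}-3-methyl-5-[tri(propan-2-yl)silyl]pent-1-en-4-yn-1-yl]oxy}(trimethyl)silane | CC(C)(C)[Si](C)(C)OCC1=CC[C@H](C#C[Si](C)(C)C)[C@@H]1O/C(O[Si](C)(C)C)=C/[C@H](C)C#C[Si](C(C)C)(C(C)C)C(C)C | intermediate
20 | trimethylsilyl ester (not isolated): trimethylsilyl (2S,3S)-2-[(1S,4S)-2-({[tert-butyl(dimethyl)silyl]oxy}methyl)-4-[(trimethylsilyl)ethynyl]cyclopent-2-en-1-yl]-3-methyl-5-[tri(propan-2-yl)silyl]pent-4-ynoate | CC(C)(C)[Si](C)(C)OCC1=C[C@@H](C#C[Si](C)(C)C)C[C@H]1[C@@H](C(=O)O[Si](C)(C)C)[C@H](C)C#C[Si](C(C)C)(C(C)C)C(C)C | intermediate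
21 | Claisen acid: (2S,3S)-2-[(1S,4S)-2-({[tert-butyl(dimethyl)silyl]oxy}methyl)-4-ethynylcyclopent-2-en-1-yl]-3-methyl-5-[tri(propan-2-yl)silyl]pent-4-ynoic acid | CC(C)(C)[Si](C)(C)OCC1=C[C@@H](C#C)C[C@H]1[C@@H](C(=O)O)[C@H](C)C#C[Si](C(C)C)(C(C)C)C(C)C | intermediate
22 | hydroxy acid: (2S,3S)-2-[(1S,2R,4S)-2-({[tert-butyl(dimethyl)silyl]oxy}methyl)-4-ethynyl-2-hydroxycyclopentyl]-3-methyl-5-[tri(propan-2-yl)silyl]pent-4-ynoic acid | CC(C)(C)[Si](C)(C)OC[C@@]1(O)C[C@@H](C#C)C[C@H]1[C@@H](C(=O)O)[C@H](C)C#C[Si](C(C)C)(C(C)C)C(C)C | intermediate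
23 | alkenylalane (not isolated): (E)-alkenyl(dimethyl)alane from 22, hydroxyl and carboxyl held as dimethylaluminium alkoxide and carboxylate | CC(C)(C)[Si](C)(C)OC[C@@]1(O[Al](C)C)C[C@@H](/C(C)=C/[Al](C)C)C[C@H]1[C@@H](C(=O)O[Al](C)C)[C@H](C)C#C[Si](C(C)C)(C(C)C)C(C)C | intermediate
24 | iodoalkene hydroxy acid: (2S,3S)-2-[(1S,2R,4S)-2-({[tert-butyl(dimethyl)silyl]oxy}methyl)-2-hydroxy-4-[(1E)-1-iodoprop-1-en-2-yl]cyclopentyl]-3-methyl-5-[tri(propan-2-yl)silyl]pent-4-ynoic acid | CC(C)(C)[Si](C)(C)OC[C@@]1(O)C[C@@H](/C(C)=C/I)C[C@H]1[C@@H](C(=O)O)[C@H](C)C#C[Si](C(C)C)(C(C)C)C(C)C | intermediate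
25 | dihydroxy acid (not isolated): (2S,3S)-2-[(1S,2R,4S)-2-hydroxy-2-(hydroxymethyl)-4-[(1E)-1-iodoprop-1-en-2-yl]cyclopentyl]-3-methylpent-4-ynoic acid | OC[C@@]1(O)C[C@@H](/C(C)=C/I)C[C@H]1[C@@H](C(=O)O)[C@H](C)C#C | intermediate
26 | bicyclic lactone: (4S,4aS,6S,7aR)-4-[(2S)-but-3-yn-2-yl]-7a-hydroxy-6-[(1E)-1-iodoprop-1-en-2-yl]hexahydrocyclopenta[c]pyran-3(1H)-one | O=C1OC[C@@]2(O)C[C@@H](/C(C)=C/I)C[C@H]2[C@@H]1[C@H](C)C#C | intermediate
27 | lactol: (4S,4aS,6S,7aR)-4-[(2S)-but-3-yn-2-yl]-6-[(1E)-1-iodoprop-1-en-2-yl]hexahydrocyclopenta[c]pyran-3,7a(1H)-diol (mixture of C-3 anomers) | OC1OC[C@@]2(O)C[C@@H](/C(C)=C/I)C[C@H]2[C@@H]1[C@H](C)C#C | intermediate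
28 | enone diol: (4R,5S)-5-[(1S,2R,4S)-2-hydroxy-2-(hydroxymethyl)-4-[(1E)-1-iodoprop-1-en-2-yl]cyclopentyl]-4-methylcyclopent-2-en-1-one | OC[C@@]1(O)C[C@@H](/C(C)=C/I)C[C@H]1[C@H]1C(=O)C=C[C@H]1C | intermediate
29 | iodoalkene acetate: [(1R,2S,4S)-1-hydroxy-4-[(1E)-1-iodoprop-1-en-2-yl]-2-[(1S,5R)-5-methyl-2-oxocyclopent-3-en-1-yl]cyclopentyl]methyl acetate | CC(=O)OC[C@@]1(O)C[C@@H](/C(C)=C/I)C[C@H]1[C@H]1C(=O)C=C[C@H]1C | intermediate
30 | 2-methylbut-3-yn-2-ol | CC(C)(O)C#C | starting material
31 | propargylic hydroperoxide: 3-hydroperoxy-3-methylbut-1-yne | CC(C)(OO)C#C | intermediate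
32 | peroxyketal alkyne: 3-[(2-methoxypropan-2-yl)peroxy]-3-methylbut-1-yne | COC(C)(C)OOC(C)(C)C#C | intermediate
33 | fragment C stannane: tributyl{(1E)-3-[(2-methoxypropan-2-yl)peroxy]-3-methylbut-1-en-1-yl}stannane | CCCC[Sn](CCCC)(CCCC)/C=C/C(C)(C)OOC(C)(C)OC | intermediate
34 | protected dienyl peroxide: [(1R,2S,4S)-1-hydroxy-4-{(2E,4E)-6-[(2-methoxypropan-2-yl)peroxy]-6-methylhepta-2,4-dien-2-yl}-2-[(1S,5R)-5-methyl-2-oxocyclopent-3-en-1-yl]cyclopentyl]methyl acetate | CC(=O)OC[C@@]1(O)C[C@@H](/C(C)=C/C=C/C(C)(C)OOC(C)(C)OC)C[C@H]1[C@H]1C(=O)C=C[C@H]1C | intermediate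
35 | CNP0204569.2: [(1R,2S,4S)-4-[(2E,4E)-6-hydroperoxy-6-methylhepta-2,4-dien-2-yl]-1-hydroxy-2-[(1S,5R)-5-methyl-2-oxocyclopent-3-en-1-yl]cyclopentyl]methyl acetate | CC(=O)OC[C@@]1(O)C[C@@H](/C(C)=C/C=C/C(C)(C)OO)C[C@H]1[C@H]1C(=O)C=C[C@H]1C | target

**Step count and weak points**

Total step count: 24. Longest linear sequence: 15 steps (steps 1, 2, 4, 5, 6, 12 to 19, 23 and 24; the line from 11 through steps 7 to 11 is equally long).

Three steps most likely to fail:

Step 13 (Ireland–Claisen). The C5 centre is secured by suprafacial transfer, but C1' depends on enolate geometry and on the boat preference, so the C-2 epimer of 21 may form alongside. In that case the mixture is taken through steps 14 to 16 unchanged. The fallback sets out from lactone 26 obtained together with its C-4 epimer, the endo lactone F1. DBU (0.3 equiv) in toluene at 60 °C equilibrates the α-centre of this rigid cis-fused lactone towards the isomer that carries the butynyl group on the convex face, away from the C3 substituent. That isomer is 26, where the fallback comes back to the route. Control of C1' thus shifts from the kinetic sigmatropic step to a thermodynamic equilibration on the bicycle.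

Step 14 (Mukaiyama hydration). Face selectivity at the C1 radical or interference by the free acid may be poor. The fallback sets out from Claisen acid 21. Me3SiCHN2 in MeOH/toluene at 0 °C gives the methyl ester F2. mCPBA with NaHCO3 in CH2Cl2 at 0 °C epoxidises the ring A double bond on the face opposite both ring substituents and gives the epoxy ester F3. LiAlH4 in THF (0 °C → rt) delivers hydride to the secondary epoxide carbon and reduces the ester, giving the diol F4. TEMPO (cat.) with PhI(OAc)2 in MeCN/H2O oxidises the primary alcohol to the acid and comes back at hydroxy acid 22.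

Step 18 (the new rhodium-catalysed hydroacylation). The terminal alkyne, the lactol resting state or the iodoalkene may divert the catalyst. The fallback uses established reactions only and sets out from bicyclic lactone 26. Hydroboration with (c-C6H11)2BH in THF at 0 °C followed by protonolysis with AcOH converts the terminal alkyne into the alkene and gives the vinyl lactone F5, sparing the iodoalkene. CH2=CHMgBr (2.2 equiv) in THF at −78 °C opens the lactone by single addition and gives the hydroxy dienone F6. Ring-closing metathesis with the second-generation Hoveyda–Grubbs catalyst (H2IMes)Cl2Ru=CH(2-i-PrOC6H4) in CH2Cl2 at 40 °C closes ring B and comes back at enone diol 28.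

**Further compounds**

F1 | step 13 | endo lactone: (4R,4aS,6S,7aR)-4-[(2S)-but-3-yn-2-yl]-7a-hydroxy-6-[(1E)-1-iodoprop-1-en-2-yl]hexahydrocyclopenta[c]pyran-3(1H)-one (C-4 epimer of 26) | O=C1OC[C@@]2(O)C[C@@H](/C(C)=C/I)C[C@H]2[C@H]1[C@H](C)C#C
F2 | step 14 | methyl ester: methyl (2S,3S)-2-[(1S,4S)-2-({[tert-butyl(dimethyl)silyl]oxy}methyl)-4-ethynylcyclopent-2-en-1-yl]-3-methyl-5-[tri(propan-2-yl)silyl]pent-4-ynoate | CC(C)(C)[Si](C)(C)OCC1=C[C@@H](C#C)C[C@H]1[C@@H](C(=O)OC)[C@H](C)C#C[Si](C(C)C)(C(C)C)C(C)C
F3 | step 14 | epoxy ester: F2 with the ring A C1=C2 double bond epoxidised on the face opposite the two ring substituents | CC(C)(C)[Si](C)(C)OC[C@@]12O[C@@H]1[C@@H](C#C)C[C@H]2[C@@H](C(=O)OC)[C@H](C)C#C[Si](C(C)C)(C(C)C)C(C)C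
F4 | step 14 | diol: (2S,3S)-2-[(1S,2R,4S)-2-({[tert-butyl(dimethyl)silyl]oxy}methyl)-4-ethynyl-2-hydroxycyclopentyl]-3-methyl-5-[tri(propan-2-yl)silyl]pent-4-yn-1-ol | CC(C)(C)[Si](C)(C)OC[C@@]1(O)C[C@@H](C#C)C[C@H]1[C@@H](CO)[C@H](C)C#C[Si](C(C)C)(C(C)C)C(C)C
F5 | step 18 | vinyl lactone: (4S,4aS,6S,7aR)-4-[(2R)-but-3-en-2-yl]-7a-hydroxy-6-[(1E)-1-iodoprop-1-en-2-yl]hexahydrocyclopenta[c]pyran-3(1H)-one | O=C1OC[C@@]2(O)C[C@@H](/C(C)=C/I)C[C@H]2[C@@H]1[C@H](C)C=C
F6 | step 18 | hydroxy dienone: (4S,5R)-4-[(1S,2R,4S)-2-hydroxy-2-(hydroxymethyl)-4-[(1E)-1-iodoprop-1-en-2-yl]cyclopentyl]-5-methylhepta-1,6-dien-3-one | OC[C@@]1(O)C[C@@H](/C(C)=C/I)C[C@H]1[C@@H](C(=O)C=C)[C@H](C)C=C
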